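**Strategy.** The plan uses the substitution pattern of ring A. Its two oxygens (O1 on C8a, OH on C7) are meta to each other and flank C8–H, C6 carries the prenyl group, and the C4a–C8a edge is shared with the pyran ring. An alkenylketene and an alkynyl ether assemble exactly this kind of 1,3-dioxygenated benzene, so both rings are cut back to one open chain. Irradiating the diazoketone should trigger Wolff rearrangement, tethered [2+2] addition, four-electron opening and six-electron closure. This makes C7–C8, C4a–C8a and C6–C7 in one operation and leaves no C6/C8 ambiguity. The chain has C2 as a benzylic ethynyl ether, C3 as a MOM ether, C4 as a silyl ether and a dienyl diazoketone terminus.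

Key step: step 16

**Conventions, assumption and design remarks**
- Ar = 4-(methoxymethoxy)-3-(3-methylbut-2-enyl)phenyl; prenyl = 3-methylbut-2-enyl; MOM = methoxymethyl; TIPS = triisopropylsilyl; TES = triethylsilyl. Flavonoid numbering (O1, C2, C3, C4, C4a, C5–C8, C8a) is also used for the open-chain compounds.
- Assumption: C4 is a temporary stereocentre that step 18 erases. Both C4 epimers from step 14 are carried on together. Names and SMILES show the Felkin–Anh (3,4-anti) epimer, which is expected to predominate.
- Side chain: a prenyl group at C6 requires the acyl unit C(=O)–CH=CH–CH2–CH=CMe2 (6-methylhepta-2,5-dienoyl). Coupling a prenyl metal with a 4-halocrotonate would insert one CH2 too many and put a homoprenyl group on C6. The unit is therefore built from 4-methylpent-3-en-1-ol (steps 12 and 13).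
- C2 and C3: C3 comes from (S)-glycerate and C2 from a chelate-controlled ketone reduction. This gives O3 directly as its MOM ether and O2 free. It needs no auxiliary and no strong Lewis acid next to the aryl MOM ether.
- Silyl groups: O4 carries TIPS while it is primary, so that it does not migrate to the C2 alkoxide in step 9. In the precursor it carries TES, which goes on without a silyl triflate and comes off with buffered fluoride.
- Handling: every compound that carries the ethynyl ether is kept at or below room temperature, away from acid, and is purified on Et3N-deactivated silica.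

**Step 1**
Reactants: 1 4-bromo-2-iodophenol
Product: 2 4-bromo-2-iodo-1-(methoxymethoxy)benzene
Conditions: MOMCl, iPr2NEt, CH2Cl2, 0 °C → rt
Reagents that add atoms: chloromethyl methyl ether, COCCl
Why: Base-mediated O-alkylation of the phenol (acetal formation) should be clean, and the MOM ether withstands the organolithium, KH and fluoride steps ahead yet leaves under mild acid in step 19.

**Step 2**
Reactants: 2 4-bromo-2-iodo-1-(methoxymethoxy)benzene; 3 tributyl(3-methylbut-2-enyl)stannane
Product: 4 4-bromo-1-(methoxymethoxy)-2-(3-methylbut-2-enyl)benzene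
Conditions: Pd(PPh3)4 (5 mol %), DMF, 80 °C
Reagents that add atoms: none
Why: Stille coupling in which zerovalent palladium inserts far faster into the C–I bond than into the C–Br bond of this electron-rich ring and the allylic stannane delivers its unsubstituted terminus, so the linear prenyl arene with the bromide intact is expected.

**Step 3**
Reactants: 5 methyl (S)-2,2-dimethyl-1,3-dioxolane-4-carboxylate
Product: 6 methyl (S)-2,3-dihydroxypropanoate
Conditions: Dowex 50W-X8 (H+ form), MeOH, rt
Reagents that add atoms: none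
Why: Acid-catalysed transketalisation to the solvent frees the diol without touching the stereocentre, which is taken from the chiral pool and becomes C3 of the target.

**Step 4**
Reactants: 6 methyl (S)-2,3-dihydroxypropanoate
Product: 7 methyl (S)-2-hydroxy-3-(triisopropylsilyloxy)propanoate
Conditions: iPr3SiCl (1.05 equiv), imidazole, DMF, 0 °C → rt
Reagents that add atoms: chlorotriisopropylsilane, CC(C)[Si](Cl)(C(C)C)C(C)C
Why: Sterically controlled silyl ether formation takes the primary hydroxyl (future O4), and the bulky TIPS group is chosen because it resists O-to-O migration when the neighbouring alkoxide is made in step 9.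

**Step 5**
Reactants: 7 methyl (S)-2-hydroxy-3-(triisopropylsilyloxy)propanoate
Product: 8 methyl (S)-2-(methoxymethoxy)-3-(triisopropylsilyloxy)propanoate
Conditions: MOMCl, iPr2NEt, Bu4NI (cat.), CH2Cl2, 0 → 40 °C
Reagents that add atoms: chloromethyl methyl ether, COCCl
Why: Acetal formation on the remaining α-hydroxyl under amine base does not enolise the ester, and the MOM oxygen later serves as the chelating donor in step 8.

**Step 6**
Reactants: 8 methyl (S)-2-(methoxymethoxy)-3-(triisopropylsilyloxy)propanoate
Product: 9 (S)-N-methoxy-2-(methoxymethoxy)-N-methyl-3-(triisopropylsilyloxy)propanamide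
Conditions: MeNH(OMe)·HCl, iPrMgCl, THF, −20 → 0 °C
Reagents that add atoms: N,O-dimethylhydroxylamine hydrochloride, CNOC.Cl
Why: Weinreb amide formation by aminolysis of the ester with the chloromagnesium amide, a low-temperature process known to preserve α-alkoxy stereocentres.

**Step 7**
Reactants: 4 4-bromo-1-(methoxymethoxy)-2-(3-methylbut-2-enyl)benzene; 9 (S)-N-methoxy-2-(methoxymethoxy)-N-methyl-3-(triisopropylsilyloxy)propanamide
Product: 11 (S)-1-Ar-2-(methoxymethoxy)-3-(triisopropylsilyloxy)propan-1-one, via aryllithium 10 (not isolated)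
Conditions: n-BuLi, THF, −78 °C; then 9, −78 → −40 °C; aq NH4Cl
Reagents that add atoms: none
Why: Bromine–lithium exchange followed by Weinreb ketone synthesis, in which the chelated tetrahedral adduct survives until the quench and so prevents both double addition and enolisation at C3.

**Step 8**
Reactants: 11 (S)-1-Ar-2-(methoxymethoxy)-3-(triisopropylsilyloxy)propan-1-one
Product: 12 (1R,2S)-1-Ar-2-(methoxymethoxy)-3-(triisopropylsilyloxy)propan-1-ol (1,2-anti)
Conditions: Zn(BH4)2 (ethereal stock solution), Et2O, −40 → −20 °C; H2O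
Reagents that add atoms: none
Why: Chelation-controlled (Cram chelate) reduction: zinc binds the ketone oxygen and the α-MOM oxygen in a five-membered ring and hydride arrives on the face opposite the CH2OTIPS arm, which sets C2 as R and 1,2-anti to C3, the relationship that becomes 2,3-trans in the pyran ring.

**Step 9**
Reactants: 12 (1R,2S)-1-Ar-2-(methoxymethoxy)-3-(triisopropylsilyloxy)propan-1-ol; 13 trichloroethylene
Product: 16 [(2S,3R)-3-Ar-3-(ethynyloxy)-2-(methoxymethoxy)propoxy]triisopropylsilane, via dichlorovinyl ether 14 (not isolated), via lithium acetylide 15 (not isolated)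
Conditions: KH, THF, 0 °C → rt; 13, −50 °C → rt; then n-BuLi (2.5–3 equiv), −78 → −40 °C; H2O
Reagents that add atoms: none
Why: Established one-pot ynol ether synthesis: addition–elimination of the potassium alkoxide on trichloroethylene gives 14, and n-BuLi then effects dehydrochlorination and chlorine–lithium exchange to acetylide 15, which water protonates, all without breaking the C2–O bond so that C2 keeps its configuration.

**Step 10**
Reactants: 16 [(2S,3R)-3-Ar-3-(ethynyloxy)-2-(methoxymethoxy)propoxy]triisopropylsilane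
Product: 17 (2S,3R)-3-Ar-3-(ethynyloxy)-2-(methoxymethoxy)propan-1-ol
Conditions: Bu4NF, THF, 0 °C → rt
Reagents that add atoms: none
Why: Fluoride-driven Si–O cleavage under basic conditions, to which the acid-sensitive ynol ether and both MOM acetals are inert.

**Step 11**
Reactants: 17 (2S,3R)-3-Ar-3-(ethynyloxy)-2-(methoxymethoxy)propan-1-ol
Product: 18 (2R,3R)-3-Ar-3-(ethynyloxy)-2-(methoxymethoxy)propanal
Conditions: Dess–Martin periodinane, pyridine, CH2Cl2, 0 °C; used at once
Reagents that add atoms: none
Why: Dess–Martin oxidation, buffered with pyridine so that the acetic acid released cannot add to the ynol ether, stops at the aldehyde and involves no base strong enough to epimerise C3 or to eliminate the C2 oxygen.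

**Step 12**
Reactants: 19 4-methylpent-3-en-1-ol; 20 1-(triphenylphosphoranylidene)propan-2-one
Product: 22 (E)-7-methylocta-3,6-dien-2-one, via 4-methylpent-3-enal 21 (not isolated)
Conditions: IBX, DMSO, rt, 20 present from the start
Reagents that add atoms: none
Why: Tandem IBX oxidation–Wittig olefination, in which the isomerisation-prone β,γ-unsaturated aldehyde 21 is captured as it forms by the stabilised ylide, a reagent class that gives E-enones.

**Step 13**
Reactants: 22 (E)-7-methylocta-3,6-dien-2-one
Product: 24 (E)-1-diazo-7-methylocta-3,6-dien-2-one, via trifluoroacetyl diketone 23 (not isolated)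
Conditions: LiN(SiMe3)2, THF, −78 °C; CF3CO2CH2CF3; dilute HCl wash; then MsN3, Et3N, H2O, MeCN, rt
Reagents that add atoms: methanesulfonyl azide, CS(=O)(=O)N=[N+]=[N-] (the two nitrogens of 24); 2,2,2-trifluoroethyl trifluoroacetate, O=C(OCC(F)(F)F)C(F)(F)F (trifluoroacetyl group of 23 only)
Why: Detrifluoroacetylative (Regitz-type) diazo transfer: kinetic α′-deprotonation and trifluoroacetylation activate the methyl group as diketone 23, which accepts N2 from the sulfonyl azide and sheds the trifluoroacetyl group, a sequence suited to enones because acyl chloride/diazomethane routes suffer dipolar cycloaddition to the C=C bond.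

**Step 14**
Reactants: 24 (E)-1-diazo-7-methylocta-3,6-dien-2-one; 18 (2R,3R)-3-Ar-3-(ethynyloxy)-2-(methoxymethoxy)propanal
Product: 26 (1R,2S,3S,6E)-1-Ar-4-diazo-1-(ethynyloxy)-3-hydroxy-2-(methoxymethoxy)-10-methylundeca-6,9-dien-5-one, via lithiated diazoketone 25 (not isolated)
Conditions: LiN(iPr)2 (slightly less than 24), THF, −78 °C; then 18, −78 °C; aq NH4Cl
Reagents that add atoms: none
Why: Aldol-type addition of a lithiated α-diazoketone to an aldehyde at low temperature forms C4–C4a, with the polar Felkin–Anh model predicting the 3,4-anti carbinol, although no control is needed because C4 is oxidised in step 18.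

**Step 15**
Reactants: 26 (1R,2S,3S,6E)-1-Ar-4-diazo-1-(ethynyloxy)-3-hydroxy-2-(methoxymethoxy)-10-methylundeca-6,9-dien-5-one
Product: 27 (1R,2R,3S,6E)-1-Ar-4-diazo-1-(ethynyloxy)-2-(methoxymethoxy)-10-methyl-3-(triethylsilyloxy)undeca-6,9-dien-5-one (open-chain ethynyl ether diazoketone)
Conditions: Et3SiCl, imidazole, DMAP (cat.), CH2Cl2, 0 °C
Reagents that add atoms: chlorotriethylsilane, CC[Si](Cl)(CC)CC
Why: Silyl ether formation with the chlorosilane and imidazole caps O4 so that it cannot trap the ketene, and avoids silyl triflates, which would endanger the diazo group, the ynol ether and the MOM acetals.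

**Step 16**
Reactants: 27 open-chain ethynyl ether diazoketone
Product: 32 (2R,3R,4S)-2-Ar-3-(methoxymethoxy)-6-(3-methylbut-2-enyl)-4-(triethylsilyloxy)chroman-7-ol, via vinylketene 28 (not isolated), via fused cyclobutenone 29 (not isolated), via dienylketene 30 (not isolated), via cyclohexadienone 31 (not isolated)
Conditions: hν (365 nm LED, Pyrex), degassed toluene (0.003 M), 5–10 °C, until N2 evolution stops; then 80 °C in the dark
Reagents that add atoms: none
Why: Proposed new method: excitation of the diazoketone expels N2 with migration of the alkenyl group (Wolff rearrangement) to give vinylketene 28, whose carbonyl carbon (future C7) bonds to the nucleophilic terminal alkyne carbon (C8) while its α-carbon (C4a) bonds to the oxygen-bearing carbon (C8a), and warming then opens cyclobutenone 29 by four-electron conrotation to dienylketene 30, which closes by six-electron disrotation (C6–C7) to dienone 31 and tautomerises to phenol 32. The closest known reaction type is the intermolecular Danheiser benzannulation of photochemically generated vinylketenes with alkoxy- or siloxyalkynes, whereas joining the two partners through O1–C2–C3–C4 has no precedent. The pyran ring closes in the [2+2] event as the six-membered half of a fused 2-oxabicyclo[4.2.0]octenone, and ring A closes in the six-electron electrocyclisation. No lasting stereocentre is made, since C4a and C6 are tetrahedral only in passing and C2, C3 and C4 are spectators that none of the intermediates can epimerise. The step needs chemoselectivity (Wolff shift faster than the 1,2-hydride shift from C4–H, cyclopropenation or ylide formation), which is helped by long-wave excitation of the diazo chromophore alone, by cold dilute solution, and by heating only after the thermally labile benzylic ynol ether has been consumed. Regiochemistry is secured twice, because ynol ether polarisation and the four-atom tether both demand C7–C8 and C4a–C8a bonding, and the endocyclic C4a=C8a bond of 30 holds ketene and alkenyl arm cis so that only the C6–C7 closure is open.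

**Step 17**
Reactants: 32 (2R,3R,4S)-2-Ar-3-(methoxymethoxy)-6-(3-methylbut-2-enyl)-4-(triethylsilyloxy)chroman-7-ol
Product: 33 (2R,3S,4S)-2-Ar-3-(methoxymethoxy)-6-(3-methylbut-2-enyl)chroman-4,7-diol
Conditions: Bu4NF, AcOH (1:1), THF, 0 °C
Reagents that add atoms: none
Why: Fluoride-mediated desilylation, buffered with acetic acid so that the 7-phenol stays protonated and the p-hydroxybenzylic C4–O bond is not lost through a quinone methide.

**Step 18**
Reactants: 33 (2R,3S,4S)-2-Ar-3-(methoxymethoxy)-6-(3-methylbut-2-enyl)chroman-4,7-diol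
Product: 34 (2R,3R)-2-Ar-7-hydroxy-3-(methoxymethoxy)-6-(3-methylbut-2-enyl)chroman-4-one
Conditions: MnO2 (activated, excess), CH2Cl2, rt
Reagents that add atoms: none
Why: MnO2 oxidation, selective for benzylic alcohols and here assisted by the para 7-OH and ortho O1 donors, converts both C4 epimers into the one ketone under neutral heterogeneous conditions that leave C2, C3 and the prenyl groups alone.

**Step 19**
Reactants: 34 (2R,3R)-2-Ar-7-hydroxy-3-(methoxymethoxy)-6-(3-methylbut-2-enyl)chroman-4-one
Product: 35 lespeflorin B1, (2R,3R)-3,7-dihydroxy-2-[4-hydroxy-3-(3-methylbut-2-enyl)phenyl]-6-(3-methylbut-2-enyl)chroman-4-one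
Conditions: HCl (3 M aq), MeOH, 45 °C
Reagents that add atoms: none
Why: Acid-catalysed acetal exchange with methanol removes the aryl MOM and the α-keto MOM ether, both of which release comparatively good leaving alcohols and so cleave below the acidity and temperature at which o-prenylphenols cyclise to chromans, while the 2,3-trans arrangement is the thermodynamically preferred one and is not scrambled.

**Compound list**
1 | 4-bromo-2-iodophenol | Oc1ccc(Br)cc1I | starting material
2 | 4-bromo-2-iodo-1-(methoxymethoxy)benzene | COCOc1ccc(Br)cc1I | intermediate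
3 | tributyl(3-methylbut-2-enyl)stannane | CCCC[Sn](CCCC)(CCCC)CC=C(C)C | starting material
4 | 4-bromo-1-(methoxymethoxy)-2-(3-methylbut-2-enyl)benzene | COCOc1ccc(Br)cc1CC=C(C)C | intermediate
5 | methyl (S)-2,2-dimethyl-1,3-dioxolane-4-carboxylate | COC(=O)[C@@H]1COC(C)(C)O1 | starting material
6 | methyl (S)-2,3-dihydroxypropanoate | COC(=O)[C@@H](O)CO | intermediate
7 | methyl (S)-2-hydroxy-3-(triisopropylsilyloxy)propanoate | COC(=O)[C@@H](O)CO[Si](C(C)C)(C(C)C)C(C)C | intermediate
8 | methyl (S)-2-(methoxymethoxy)-3-(triisopropylsilyloxy)propanoate | COC(=O)[C@@H](OCOC)CO[Si](C(C)C)(C(C)C)C(C)C | intermediate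
9 | (S)-N-methoxy-2-(methoxymethoxy)-N-methyl-3-(triisopropylsilyloxy)propanamide | CON(C)C(=O)[C@@H](OCOC)CO[Si](C(C)C)(C(C)C)C(C)C | intermediate
10 | [4-(methoxymethoxy)-3-(3-methylbut-2-enyl)phenyl]lithium | [Li]c1ccc(OCOC)c(CC=C(C)C)c1 | intermediate
11 | (S)-1-Ar-2-(methoxymethoxy)-3-(triisopropylsilyloxy)propan-1-one | O=C(c1ccc(OCOC)c(CC=C(C)C)c1)[C@@H](OCOC)CO[Si](C(C)C)(C(C)C)C(C)C | intermediate
12 | (1R,2S)-1-Ar-2-(methoxymethoxy)-3-(triisopropylsilyloxy)propan-1-ol | O[C@H](c1ccc(OCOC)c(CC=C(C)C)c1)[C@@H](OCOC)CO[Si](C(C)C)(C(C)C)C(C)C | intermediate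
13 | trichloroethylene | ClC=C(Cl)Cl | starting material
14 | (E)-1,2-dichlorovinyl ether of 12 | Cl/C=C(/Cl)O[C@H](c1ccc(OCOC)c(CC=C(C)C)c1)[C@@H](OCOC)CO[Si](C(C)C)(C(C)C)C(C)C | intermediate
15 | lithium acetylide of 16 (2-lithioethynyl ether) | [Li]C#CO[C@H](c1ccc(OCOC)c(CC=C(C)C)c1)[C@@H](OCOC)CO[Si](C(C)C)(C(C)C)C(C)C | intermediate
16 | [(2S,3R)-3-Ar-3-(ethynyloxy)-2-(methoxymethoxy)propoxy]triisopropylsilane | C#CO[C@H](c1ccc(OCOC)c(CC=C(C)C)c1)[C@@H](OCOC)CO[Si](C(C)C)(C(C)C)C(C)C | intermediate
17 | (2S,3R)-3-Ar-3-(ethynyloxy)-2-(methoxymethoxy)propan-1-ol | C#CO[C@H](c1ccc(OCOC)c(CC=C(C)C)c1)[C@@H](OCOC)CO | intermediate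
18 | (2R,3R)-3-Ar-3-(ethynyloxy)-2-(methoxymethoxy)propanal | C#CO[C@H](c1ccc(OCOC)c(CC=C(C)C)c1)[C@@H](OCOC)C=O | intermediate
19 | 4-methylpent-3-en-1-ol | CC(C)=CCCO | starting material
20 | 1-(triphenylphosphoranylidene)propan-2-one | CC(=O)C=P(c1ccccc1)(c1ccccc1)c1ccccc1 | starting material
21 | 4-methylpent-3-enal | CC(C)=CCC=O | intermediate
22 | (E)-7-methylocta-3,6-dien-2-one | CC(=O)/C=C/CC=C(C)C | intermediate
23 | (E)-1,1,1-trifluoro-9-methyldeca-5,8-diene-2,4-dione | O=C(CC(=O)/C=C/CC=C(C)C)C(F)(F)F | intermediate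
24 | (E)-1-diazo-7-methylocta-3,6-dien-2-one | [N-]=[N+]=CC(=O)/C=C/CC=C(C)C | intermediate
25 | (E)-1-diazo-1-lithio-7-methylocta-3,6-dien-2-one | [Li]C(=[N+]=[N-])C(=O)/C=C/CC=C(C)C | intermediate
26 | (1R,2S,3S,6E)-1-Ar-4-diazo-1-(ethynyloxy)-3-hydroxy-2-(methoxymethoxy)-10-methylundeca-6,9-dien-5-one | C#CO[C@H](c1ccc(OCOC)c(CC=C(C)C)c1)[C@@H](OCOC)[C@@H](O)C(=[N+]=[N-])C(=O)/C=C/CC=C(C)C | intermediate
27 | (1R,2R,3S,6E)-1-Ar-4-diazo-1-(ethynyloxy)-2-(methoxymethoxy)-10-methyl-3-(triethylsilyloxy)undeca-6,9-dien-5-one (key-step precursor) | C#CO[C@H](c1ccc(OCOC)c(CC=C(C)C)c1)[C@@H](OCOC)[C@@H](O[Si](CC)(CC)CC)C(=[N+]=[N-])C(=O)/C=C/CC=C(C)C | intermediate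
28 | vinylketene O=C7=C4a(C4 chain)(CH=CH–CH2CH=CMe2), ethynyl ether intact, C2–C4 as in 27 | C#CO[C@H](c1ccc(OCOC)c(CC=C(C)C)c1)[C@@H](OCOC)[C@@H](O[Si](CC)(CC)CC)C(=C=O)/C=C/CC=C(C)C | intermediate
29 | fused cyclobutenone (2-oxabicyclo[4.2.0]oct-1(8)-en-7-one; C4a quaternary, configuration not defined), C2–C4 as in 27 | O=C1C=C2O[C@H](c3ccc(OCOC)c(CC=C(C)C)c3)[C@@H](OCOC)[C@@H](O[Si](CC)(CC)CC)C12/C=C/CC=C(C)C | intermediate
30 | dienylketene (3,4-dihydro-2H-pyran with ketenyl group on C8a and dienyl arm on C4a) | O=C=CC1=C(/C=C/CC=C(C)C)[C@H](O[Si](CC)(CC)CC)[C@H](OCOC)[C@@H](c2ccc(OCOC)c(CC=C(C)C)c2)O1 | intermediate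
31 | cyclohexa-2,4-dienone tautomer of 32 (C6 tetrahedral, configuration not defined) | O=C1C=C2O[C@H](c3ccc(OCOC)c(CC=C(C)C)c3)[C@@H](OCOC)[C@@H](O[Si](CC)(CC)CC)C2=CC1CC=C(C)C | intermediate
32 | (2R,3R,4S)-2-Ar-3-(methoxymethoxy)-6-(3-methylbut-2-enyl)-4-(triethylsilyloxy)chroman-7-ol (2,3-trans; key-step product) | CC(C)=CCc1cc([C@H]2Oc3cc(O)c(CC=C(C)C)cc3[C@H](O[Si](CC)(CC)CC)[C@@H]2OCOC)ccc1OCOC | intermediate
33 | (2R,3S,4S)-2-Ar-3-(methoxymethoxy)-6-(3-methylbut-2-enyl)chroman-4,7-diol | CC(C)=CCc1cc([C@H]2Oc3cc(O)c(CC=C(C)C)cc3[C@H](O)[C@@H]2OCOC)ccc1OCOC | intermediate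
34 | (2R,3R)-2-Ar-7-hydroxy-3-(methoxymethoxy)-6-(3-methylbut-2-enyl)chroman-4-one | CC(C)=CCc1cc([C@H]2Oc3cc(O)c(CC=C(C)C)cc3C(=O)[C@@H]2OCOC)ccc1OCOC | intermediate
35 | lespeflorin B1, (2R,3R)-3,7-dihydroxy-2-[4-hydroxy-3-(3-methylbut-2-enyl)phenyl]-6-(3-methylbut-2-enyl)chroman-4-one | CC(C)=CCc1cc([C@H]2Oc3cc(O)c(CC=C(C)C)cc3C(=O)[C@@H]2O)ccc1O | target

**Total step count:** 19. **Longest linear sequence:** 15 (steps 3–11, then 14–19).

**Steps most likely to fail**

Step 16 (key step). After loss of N2 the free-carbene pathway may win, with hydride migrating from C4 to the carbene carbon. The ketene may also oligomerise before it reaches the alkyne, or the benzylic ynol ether may rearrange sigmatropically before it is intercepted. The fallback uses known chemistry and runs from 4 (and 3) to 35.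
- Bromine–lithium exchange on 4 and a DMF quench give 4-(methoxymethoxy)-3-(3-methylbut-2-enyl)benzaldehyde F1.
- Commercial 1-(5-bromo-2,4-dihydroxyphenyl)ethanone is protected with MOMCl/iPr2NEt as 1-[5-bromo-2,4-bis(methoxymethoxy)phenyl]ethanone F2. Stille coupling with 3 (Pd(PPh3)4, DMF, 100 °C) then gives 1-[2,4-bis(methoxymethoxy)-5-(3-methylbut-2-enyl)phenyl]ethanone F3.
- Claisen–Schmidt condensation of F3 with F1 (KOH, EtOH) gives the (E)-chalcone F4.
- Juliá–Colonna epoxidation (poly-L-leucine, urea·H2O2, DBU, THF) is a nucleophilic oxidation that ignores the prenyl alkenes. It gives the (αR,βS)-epoxychalcone F5.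
- HCl in MeOH at 45 °C strips the three MOM groups. The liberated 2'-phenol opens the epoxide at the benzylic carbon with inversion, and this closes the pyranone ring to 35.

In this variant ring A is bought rather than built.

Step 14. The base or the lithiated diazoketone may remove a doubly allylic proton or add in conjugate fashion to a second enone. The aldehyde may also enolise and expel the C2 oxygen substituent. The fallback runs from 18 and 22 to 27 and forms C4–C4a before the diazo group exists.
- The kinetic lithium enolate of 22 (LiN(iPr)2, THF, −78 °C, the same α′-deprotonation as in step 13) adds to 18 and gives the β-hydroxy enone F6.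
- Et3SiCl/imidazole gives the triethylsilyl ether F7.
- LiN(SiMe3)2 followed by CF3CO2CH2CF3 gives the α-trifluoroacetyl ketone F8.
- MsN3/Et3N/H2O in MeCN transfers the diazo group with loss of the trifluoroacetyl group, which gives 27.

Step 9. The hindered secondary potassium alkoxide may attack trichloroethylene only sluggishly. While it waits, silicon may migrate from O4 to O2, or the excess base may deprotonate the benzylic position. The fallback runs from 12 to 16 and never generates the free alkoxide.
- Formylation (formic acetic anhydride, pyridine, 0 °C) gives the formate F9.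
- Dichloromethylenation of the formate carbonyl (PPh3, CCl4, THF, 60 °C) gives the 2,2-dichlorovinyl ether F10.
- n-BuLi (THF, −78 °C) followed by water gives 16.

**Further compounds**
F1 | step 16 | 4-(methoxymethoxy)-3-(3-methylbut-2-enyl)benzaldehyde | O=Cc1ccc(OCOC)c(CC=C(C)C)c1
F2 | step 16 | 1-[5-bromo-2,4-bis(methoxymethoxy)phenyl]ethanone | CC(=O)c1cc(Br)c(OCOC)cc1OCOC
F3 | step 16 | 1-[2,4-bis(methoxymethoxy)-5-(3-methylbut-2-enyl)phenyl]ethanone | CC(=O)c1cc(CC=C(C)C)c(OCOC)cc1OCOC
F4 | step 16 | (E)-1-[2,4-bis(methoxymethoxy)-5-(3-methylbut-2-enyl)phenyl]-3-Ar-prop-2-en-1-one | O=C(/C=C/c1ccc(OCOC)c(CC=C(C)C)c1)c1cc(CC=C(C)C)c(OCOC)cc1OCOC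
F5 | step 16 | [2,4-bis(methoxymethoxy)-5-(3-methylbut-2-enyl)phenyl][(2R,3S)-3-Ar-oxiran-2-yl]methanone | O=C(c1cc(CC=C(C)C)c(OCOC)cc1OCOC)[C@@H]1O[C@H]1c1ccc(OCOC)c(CC=C(C)C)c1
F6 | step 14 | (1R,2S,3S,6E)-1-Ar-1-(ethynyloxy)-3-hydroxy-2-(methoxymethoxy)-10-methylundeca-6,9-dien-5-one | C#CO[C@H](c1ccc(OCOC)c(CC=C(C)C)c1)[C@@H](OCOC)[C@@H](O)CC(=O)/C=C/CC=C(C)C
F7 | step 14 | triethylsilyl ether of F6 | C#CO[C@H](c1ccc(OCOC)c(CC=C(C)C)c1)[C@@H](OCOC)[C@@H](O[Si](CC)(CC)CC)CC(=O)/C=C/CC=C(C)C
F8 | step 14 | 4-(trifluoroacetyl) derivative of F7 (C4a configuration not defined) | C#CO[C@H](c1ccc(OCOC)c(CC=C(C)C)c1)[C@@H](OCOC)[C@@H](O[Si](CC)(CC)CC)C(C(=O)C(F)(F)F)C(=O)/C=C/CC=C(C)C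
F9 | step 9 | (1R,2S)-1-Ar-2-(methoxymethoxy)-3-(triisopropylsilyloxy)propyl formate | O=CO[C@H](c1ccc(OCOC)c(CC=C(C)C)c1)[C@@H](OCOC)CO[Si](C(C)C)(C(C)C)C(C)C
F10 | step 9 | 2,2-dichlorovinyl ether of 12 | ClC(Cl)=CO[C@H](c1ccc(OCOC)c(CC=C(C)C)c1)[C@@H](OCOC)CO[Si](C(C)C)(C(C)C)C(C)C
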